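Each incoming ligand that enters a complex leaves the charge, and a closed flask keeps that count: a complex with two exchanged holds two of them. I ask how much of that complex the asked flask reaches, given these runs.

the same everywhere: starting complex 0.50 M

|  | incoming ligand | remark | time |
|---|---|---|---|
| Wednesday's | 0.75 M | the very flask that is asked about, followed so far |  |
| Friday's | 1.1 M | run made earlier |  |
| flask | 0.750 M |  | 2.5 d |

| Wednesday's: time / h | Wednesday's: complex with two exchanged / % | Friday's: time / h | Friday's: complex with two exchanged / % |
|---|---|---|---|
| 2.50 | 9.9 | 2.50 | 17.9 |
| 3.00 | 10.7 | 4.00 | 25.2 |
| 4.00 | 13.6 | 6.00 | 30.8 |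
| 5.00 | 15.8 | 10.0 | 30.9 |
| 8.00 | 19.1 | 15.0 | 26.9 |
| 10.0 | 19.2 | 25.0 | 16.2 |
| 12.0 | 18.1 | 40.0 | 7.2 |

(each reading ± 0.5 percentage points)

* the best time, 2.5 d at the latest, for complex with two exchanged
* the amount of complex with two exchanged, in percent of the starting complex charged, at that time
* the first time at which complex with two exchanged reaches 5.6%, in the same percent



I build the flask up in layers. With the two exchanges and nothing else, 0.750 M of incoming ligand on 0.50 M of starting complex gives a ceiling of 75.0%, less than the whole charge, with incoming ligand as the limiting reagent.

Next comes a loss. Friday's readings fall from 26.9% at 15.0 h to 7.2% at 40.0 h, which reads as a half-time of 0.548 d, shorter than the 2.5 d allowed. So I expect the rise in the asked flask to turn into a peak inside the limit, and Wednesday's readings, which are that flask's so far, put it between 8.00 h and 10.0 h, within their scatter. Wednesday's highest reading, 19.2%, is a quarter of the ceiling.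

The rest I do not model; I measure it against a zero. As my zero I take the statistical case, a peak that is a fixed share of the ligand charged with the starting complex held at its charge, so its logarithm rises against the logarithm of the ligand charge with slope one. Friday's highest reading, 30.9%, and Wednesday's, 19.2%, give a slope of 1.24, more than one: this is the ligand exponent, a reading with the scatter of those two readings. The asked flask has Wednesday's charge, so the exponent moves nothing, and I commit to about 19.2%.

The forecast, holding that “the answer comes almost directly from its readings”, gives 0.37 d (0.32 d to 0.41 d), 19.4% (18.8% to 20.1%) and 0.063 d (0.048 d to 0.08 d).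

The flask gives its best at 0.391 d, earlier than the limit, with 18.8%, and first reaches the asked amount at 0.0648 d.

    starting complex + incoming ligand ⇌ leaving ligand + complex with one exchanged (K = 2.57, k = 0.677 L mol⁻¹ h⁻¹)
    complex with one exchanged + incoming ligand ⇌ leaving ligand + complex with two exchanged (K = 15.3, k = 0.292 L mol⁻¹ h⁻¹)
    complex with two exchanged → over-reaction product (k = 0.0628 h⁻¹)
    incoming ligand → decomposed reagent (k = 0.0668 h⁻¹)

Now I take the neighbouring flask, with 1.3 M of incoming ligand and the other charges as in the recipe. That charge is more than in either run, so the exponent is stretched past the range it was read from. The charge ratio raised to the ligand exponent gives a factor of 1.98, and this carries the flask's 18.8% to 37.3%. The simulated neighbouring flask reaches a best of 37.5%.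

The data are calculated from invented constants, and the scatter is random.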